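The readings are calculated for substances that don't exist; the scatter is artificial.

- Decide first to read each run as two first-order steps in series, free monomer to monomer in chains to something unseen, for then one ratio of two read constants gives the height of the peak.

common to all: initiator 6.2 mM

| run | free monomer | remark | time |
|---|---|---|---|
| alder | 0.25 M | the very flask that is asked about, followed so far |  |
| maple | 0.12 M | run made earlier |  |
| flask | 0.25 M |  | 50 min |

| run | time / min | monomer in chains / % | free monomer / % |
|---|---|---|---|
| alder | 1.00 | 12.7 | 87.9 |
| alder | 2.00 | 22.8 | 73.2 |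
| alder | 3.00 | 34.0 | 62.8 |
| alder | 4.00 | 40.6 | 55.8 |
| alder | 5.00 | 44.9 | 47.0 |
| alder | 6.00 | 50.8 | 42.0 |
| maple | 1.33 | 18.9 | 80.4 |
| maple | 4.00 | 41.9 | 54.8 |
| maple | 8.00 | 55.7 | 29.5 |
| maple | 10.0 | 56.1 | 23.7 |
| maple | 15.0 | 51.1 | 11.1 |
| maple | 20.0 | 44.6 | 4.9 |

(standard deviation of a reading: 1 percentage point)

- the moment within 50 min at which there is most monomer in chains
- the amount of monomer in chains, in percent of the free monomer charged, at that time
- the first time at which monomer in chains reaches 27 %, in the same percent, in min



- Fastest rung: free monomer falls pseudo-first-order, read as 0.151 min⁻¹ in the maple run and 0.148 min⁻¹ in the alder run, so you may treat the percent curves of the two charges as one, with a free-monomer lifetime of 6.63 min.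
- Next rung: from 10.0 min to 20.0 min the maple run loses 30 percentage points of free monomer plus chains while holding a mean 50.7 % in chains. Chains therefore drain at 0.0597 min⁻¹, a lifetime of 16.7 min, longer than that of free monomer, so chains pile up first.
- Slowest rung: the 50 min allowed is longer than the chain lifetime, so you should expect the peak inside the run and a falling curve at its end.
- Divide the two constants: 2.53 is the make-to-drain ratio κ. Its zero is the symmetric case, κ = 1, where the peak stands at 36.8 %.
- Above that zero, the peak height is κ^(1/(1 − κ)) and its time is ln(κ)/(make constant − drain constant). My reckoning thus gives 54.5 % at 10.2 min, where [monomer in chains]/[free monomer] equals κ. Interpolating the alder readings puts 27 % at 2.38 min.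
- The forecast gives 55 % at 9 min and 27 % at 2.3 min, and of the two charges it says: “percent curves roughly coincide”. My peak time is later than its own.
- The alder flask peaks at 54.9 % at 10.5 min, later than forecast, and reaches 27 % at 2.28 min.

    free monomer + growing radical → monomer in chains + growing radical, rate k1*[growing radical]*[free monomer] (k = 52100 M⁻¹ s⁻¹)
    free monomer + initiating radical → growing radical + monomer in chains (k = 1.25 × 10⁶ M⁻¹ s⁻¹)
    2 growing radical → dead chain (k = 7.00 × 10⁸ M⁻¹ s⁻¹)
    monomer in chains → over-reaction product (k = 0.0558 min⁻¹)
    initiator → 2 initiating radical (k = 0.0156 min⁻¹)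

- At 4.56 min the alder flask makes monomer in chains 3.12 times faster than it uses it up, and at its peak [monomer in chains]/[free monomer] stands at 2.53 against κ = 2.53. For a neighbour flask charged with 0.011 M of initiator, scaling κ by the square root of the initiator charges gives 3.36 and a reckoned peak of 59.8 %, and that neighbour reaches 60.6 %.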